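Compound numbers are those of the steps and the compound list. Positions use labdane numbering (ring A = C1–C5 and C10, ring B = C5–C10); α is the face of ring B that carries the C5 hydrogen.

## Analysis of the target

Target 23 is a bicyclic labdane-type diterpenoid acetate: a decalin of ring A and ring B with a gem-dimethyl group at C4, an angular methyl on the quaternary C10, a tertiary alcohol bearing a methyl group at C8 and, at C9, the chain C11–C15 with a methyl-bearing stereocentre at C13 and a primary acetate at C15. There are five stereocentres: C5, C10, C9 and C8 are contiguous around ring B and C13 is remote. The hydrogen on C5, the methyl on C10, the hydrogen on C9 and the hydroxyl on C8 all lie on the α face, so the rings are cis-fused (the 10-epi series; 5S,8R,9R,10R), and ring A, the side chain and the C8 methyl share the other face; C13 is S. The tertiary C8 alcohol is the sensitive group, because acid would ionise it next to C9 and C10 and invite elimination or a methyl shift; the acetate does not tolerate hydrides, organometallics or hydroxide and therefore has to come last. The difficulty is the cis ring fusion with a quaternary C10 flanked through C5 by the gem-dimethyl C4: trans-selective polyene cyclisations and the trans-labdane natural products do not lead to it, two of the four ring stereocentres are fully substituted, and C13 is too far from the ring to be controlled by it. The strategy rests on the C5–C10 bond shared by both rings: with a carbonyl at C9, C10 and C5 are the α- and β-carbons of a 2-methylcyclohexenone (ring B) and C1–C4 are the four carbons of a butadiene, so a [4+2] cycloaddition forms C1–C10 and C4–C5 and can only give the cis fusion. An oxygen placed on C3 by the diene then allows both methyl groups to be put on C4, and the C9 carbonyl is the handle for attaching the chain and for setting C8 and C9.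

## Retrosynthetic reasoning

**23 ⇒ 22 ⇒ 21 (C15–O acyl bond, then O–Si).** The acetate is removed first in the analysis because it would not survive the hydroboration and alkaline oxidation that create C8 and C9. Diol 22 has to be acetylated at the primary hydroxyl only, which the hindered tertiary C8 hydroxyl makes easy. 22 comes from silyl ether 21 by desilylation.

**21 ⇒ 19 (C8–O and C9–H).** Both bonds are cut together to the tetrasubstituted C8=C9 alkene 19. The forward hydroboration–oxidation is a syn addition, so a single facial choice sets both centres. It has to place boron on C8 (away from quaternary C10) and attack the α face, the convex face of the cis-fused bicycle, where only the C10 methyl and the C5 hydrogen stand.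

**19 ⇒ 13 + 18 (C9–C11).** This is the bond joining ring and chain. Cutting it makes the route convergent and brings C13 in ready-made. Forward, the alkenyl triflate 13 is coupled with the primary alkylborane 18, itself formed in the flask from terminal alkene 17. The triflate is regiodefined because C10 has no hydrogen.

**17 ⇒ 16 ⇒ 15 ⇒ 14 (side chain from the chiral pool).** C13 and its two methylene arms are C3, C2/C1 and C4/C5 of (S)-citronellol 14. The citronellol chain is three carbons too long at the alkene end. Oxidative cleavage of its C6=C7 bond gives acid 16 (after protection as 15), and oxidative decarboxylation removes C6 and leaves the terminal alkene of 17. No stereocentre has to be made.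

**13 ⇒ 12 ⇒ 11 (C9–O triflate, C8–CH3).** The triflate comes from the only possible enolate of ketone 12. The C8 methyl is cut back to ketone 11, whose only enolisable position is C8.

**11 ⇒ 10 ⇒ 8 ⇒ 7 (removal of auxiliary functionality).** The C9 ketone of 11 is unmasked from dioxolane 10. The C3 methylene of 10 is traced to the C3 ketone of 8 (reduction through hydrazone 9), and the C1–C2 single bond to the enone alkene of 7. These steps only erase the functionality that the next disconnection needs.

**7 ⇒ 5 ⇒ 4 (two C4–CH3 bonds, C9 ketal).** In enone 5, C2 is vinylic and C10 is quaternary, so C4 is the only carbon that can be enolised. Two enolate methylations (through 6) build the gem-dimethyl group without regiochemical ambiguity. The C9 carbonyl of 4 also has α-hydrogens (C8) and is therefore masked first, which is possible because a saturated ketone is ketalised in preference to an enone.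

**4 ⇒ 1 + 2 (C1–C10 and C4–C5).** These two bonds remove ring A entirely and leave the commercial enone 1 and diene 2. The forward cycloaddition (through 3) must bond the CH2 terminus of 2 to the β-carbon of 1, must select one face of 1, and gives the cis fusion by necessity.

## Alternatives that were turned down

**Alternative 1: cationic bicyclisation of an epoxy polyene.**
- Disconnection: C4–C5 and C9–C10 are cut together, opening both rings to the open-chain epoxide A1, which already carries C13 and the acetate.
- Forward key step: a strong aluminium Lewis acid ionises the (R)-epoxide of A1 at C4, the Z-configured C5=C10 alkene attacks through C5, and the allylsilane unit closes ring B through C9 and loses silicon, giving A2 with a C8=C17 methylene.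
- For it: two rings and three new stereocentres in one step. The exocyclic alkene of A2 is a good handle for the C8 alcohol (face-selective epoxidation, hydride opening). In ring construction it is more step-economical than the chosen route.
- Against it: the cis fusion depends on the Z geometry of C5=C10 being transferred by strictly anti addition. Any lifetime of a tertiary C10 cation lets the stereochemical memory leak toward the trans series, and Z trisubstituted alkenes cyclise less cleanly than E ones. A1 needs an enantiopure epoxide, a Z alkene and a defined allylsilane geometry, all built linearly. The C3 hydroxyl of A2 is not in the target and costs a deoxygenation in the presence of the acetate.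
- Comparison: the chosen strategy obtains the cis fusion from a concerted cycloaddition on a ring alkene, where no leak is possible, and starts from commercial partners. It pays with more functional-group steps after the key step.

**Alternative 2: anionic oxy-Cope rearrangement of a bridged carbinol.**
- Disconnection: the C9–C10 bond is traced through a [3,3] shift to the C2–C7 bond of the bicyclo[2.2.2]octenol A3.
- Forward key step: a potassium base with a crown ether deprotonates A3, and the alkoxide rearranges through the boat transition state enforced by the bicycle, forming C9–C10, breaking C2–C7 and closing ring B as the enolate A4.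
- For it: the rigid bicycle transmits its configuration to C5, C10 and C9 at once. C9 is set in the ring-forming step, which is stronger than the chosen route, where C9 waits for a late hydroboration. The C8 methyl is in place, and A4 could be hydroxylated at C8.
- Against it: A3 is itself demanding. It needs an enantiopure bicyclic ketone and the face-selective addition of a stereodefined alkenyl metal that carries the whole chain. A4 has oxygen at C7 and a C1=C2 alkene, neither present in the target, and removing a C7 carbonyl next to a tertiary C8 alcohol is awkward because reducing conditions tend to cleave the α C–O bond.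
- Comparison: the chosen route reaches the decalin in one step from commercial compounds and leaves oxygen exactly at C9, where it is needed. Its only superfluous function, the C3 oxygen, is removed by a robust reduction.

**Alternative 3: intramolecular Diels–Alder reaction of an acyclic triene.**
- Disconnection: C5–C10 and C8–C9 are cut, opening both rings to the triene A5.
- Forward key step: a chiral cationic boron Lewis acid activates the Z-enoate of A5, which adds to the tethered 2-silyloxydiene to give A6.
- For it: four contiguous stereocentres (C5, C8, C9, C10) arise in one catalytic step, the Z-enoate placing the C9 hydrogen cis to the C10 methyl. On stereocentres set per step it is stronger than the chosen route.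
- Against it: the dienophile is a β,β-disubstituted enoate that must form a quaternary centre at its β-carbon, and is poorly reactive. The Lewis acid can isomerise the Z-enoate or cleave the silyl enol ether, and three defined alkenes must be built into A5. A6 has the wrong oxidation pattern: the C7 oxygen must go, C8 is a methine that must become a tertiary alcohol, and the C11 ester must be extended by five carbons including C13.
- Comparison: the chosen intermolecular cycloaddition sets fewer centres but uses commercial partners, and the chain arrives later in one piece by cross-coupling.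

Key step: step 1

Remark (assumption): the sense of induction for an enone without a vinylic α-hydrogen is assumed to give (4aS,8aS)-4 with the catalyst derived from (S)-α,α-diphenylprolinol; if it proves opposite, the mirror-image catalyst would be used and nothing else changes.

## Route

Step 1
Reactants: 1 2-methylcyclohex-2-en-1-one; 2 (E)-1-methoxy-3-(trimethylsilyloxy)buta-1,3-diene
Product: 4 (4aS,8aS)-8a-methyl-3,4,4a,5-tetrahydronaphthalene-1,6(2H,8aH)-dione, via silyl enol ether cycloadduct 3 (not isolated)
Conditions: (S)-3,3-diphenyl-1-(2-methylphenyl)tetrahydro-1H,3H-pyrrolo[1,2-c][1,3,2]oxazaborole (20 mol %), HNTf2 (18 mol %), CH2Cl2, −78 → −20 °C; then 1 M HCl, THF, 0 °C → rt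
Reagents that add atoms: none
Why: The protonated oxazaborolidine binds the carbonyl oxygen of 1 and lowers the enone LUMO, and diene 2 then adds in a concerted, asynchronous [4+2] in which its CH2 terminus bonds to the β-carbon of 1 (C4–C5) ahead of the methoxy-bearing terminus bonding to the methyl-bearing α-carbon (C1–C10). The closest known reaction type is the oxazaborolidinium-catalysed enantioselective Diels–Alder reaction of cyclic enones with 2-silyloxydienes. Ring A closes as the six-membered ring of the cycloaddition, both new bonds forming on one face of the ring alkene of 1, so the fusion must be cis. The relative configuration of C5 and C10 is thus fixed by the suprafacial addition, and their absolute configuration by the catalyst, whose aryl groups screen one face of the bound enone. The required regiochemistry is secured by the methoxy and silyloxy donors, which put the largest HOMO coefficient on the CH2 terminus of 2. The required facial selectivity rests on the catalyst alone, since 1 has no stereocentre. Aqueous acid then cleaves the silyl enol ether of 3 and expels methanol by β-elimination, which erases the methoxy-bearing centre and leaves the C1=C2–C3 enone of 4.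

Step 2
Reactants: 4 (4aS,8aS)-8a-methyl-3,4,4a,5-tetrahydronaphthalene-1,6(2H,8aH)-dione
Product: 5 (4a'S,8a'S)-8a'-methyl-3',4',4a',5'-tetrahydro-2'H-spiro[[1,3]dioxolane-2,1'-naphthalen]-6'(8a'H)-one
Conditions: Me3SiOCH2CH2OSiMe3 (1.5 equiv), Me3SiOTf (5 mol %), CH2Cl2, −78 → −20 °C; pyridine quench
Reagents that add atoms: 1,2-bis(trimethylsilyloxy)ethane, C[Si](C)(C)OCCO[Si](C)(C)C
Why: Lewis-acid-catalysed ketalisation with the bis-silyl ether of the diol; at low temperature the saturated C9 ketone forms the dioxolane while the less electrophilic conjugated C3 carbonyl is left, the established chemoselectivity of this ketalisation. No stereocentre is touched.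

Step 3
Reactants: 5 (4a'S,8a'S)-8a'-methyl-3',4',4a',5'-tetrahydro-2'H-spiro[[1,3]dioxolane-2,1'-naphthalen]-6'(8a'H)-one
Product: 7 (4a'S,8a'R)-5',5',8a'-trimethyl-3',4',4a',5'-tetrahydro-2'H-spiro[[1,3]dioxolane-2,1'-naphthalen]-6'(8a'H)-one, via monomethyl enone 6 (not isolated)
Conditions: LiN(i-Pr)2 (1.1 equiv), THF, −78 °C; MeI, −78 → 0 °C; then LiN(i-Pr)2 (1.3 equiv), −78 °C; MeI, DMPU, −78 °C → rt
Reagents that add atoms: iodomethane, CI
Why: Kinetic α'-enolate alkylation of an enone: C2 is vinylic and C10 has no hydrogen, so the only enolate is the cross-conjugated one at C4, and two rounds of methylation make C4 quaternary. The C9 ketal removes the only other acidic site.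

Step 4
Reactants: 7 (4a'S,8a'R)-5',5',8a'-trimethyl-3',4',4a',5'-tetrahydro-2'H-spiro[[1,3]dioxolane-2,1'-naphthalen]-6'(8a'H)-one
Product: 8 (4a'S,8a'R)-5',5',8a'-trimethyl-3',4',4a',7',8',8a'-hexahydro-2'H-spiro[[1,3]dioxolane-2,1'-naphthalen]-6'(5'H)-one
Conditions: H2 (1 atm), 10% Pd/C, EtOAc, rt
Reagents that add atoms: none
Why: Heterogeneous catalytic hydrogenation of the disubstituted enone alkene; C1 and C2 become methylene groups, so no stereocentre is created, and ketal and ketone are inert.

Step 5
Reactants: 8 (4a'S,8a'R)-5',5',8a'-trimethyl-3',4',4a',7',8',8a'-hexahydro-2'H-spiro[[1,3]dioxolane-2,1'-naphthalen]-6'(5'H)-one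
Product: 10 (4a'S,8a'R)-5',5',8a'-trimethyloctahydro-2'H-spiro[[1,3]dioxolane-2,1'-naphthalene], via hydrazone 9 (not isolated)
Conditions: N2H4·H2O, KOH, diethylene glycol, 130 °C; then distil to 200 °C
Reagents that add atoms: none
Why: Wolff–Kishner reduction (Huang–Minlon procedure): hydrazone 9 forms at the hindered C3 ketone and loses N2 under base at high temperature, a reduction long used on 4,4-dimethyl-3-ketones. The ketal is base-stable and no stereocentre is α to C3.

Step 6
Reactants: 10 (4a'S,8a'R)-5',5',8a'-trimethyloctahydro-2'H-spiro[[1,3]dioxolane-2,1'-naphthalene]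
Product: 11 (4aS,8aR)-5,5,8a-trimethyloctahydronaphthalen-1(2H)-one
Conditions: 2 M HCl, THF, rt → 45 °C
Reagents that add atoms: water, O
Why: Acid-catalysed ketal hydrolysis; C5 is β to the carbonyl and C10 is quaternary, so the ring fusion cannot epimerise.

Step 7
Reactants: 11 (4aS,8aR)-5,5,8a-trimethyloctahydronaphthalen-1(2H)-one
Product: 12 (4aS,8aR)-2,5,5,8a-tetramethyloctahydronaphthalen-1(2H)-one (both C2 epimers)
Conditions: LiN(i-Pr)2 (1.05 equiv), THF, −78 °C; MeI, −78 → 0 °C
Reagents that add atoms: iodomethane, CI
Why: Enolate alkylation; C10 is quaternary, so only C8 can be deprotonated. The new C8 centre should form as a mixture of epimers, which is of no consequence because C8 becomes sp2 in step 8.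

Step 8
Reactants: 12 (4aS,8aR)-2,5,5,8a-tetramethyloctahydronaphthalen-1(2H)-one
Product: 13 (4aS,8aR)-2,5,5,8a-tetramethyl-3,4,4a,5,6,7,8,8a-octahydronaphthalen-1-yl trifluoromethanesulfonate
Conditions: KN(SiMe3)2, THF, −78 → 0 °C; PhNTf2, 0 °C → rt
Reagents that add atoms: N-phenylbis(trifluoromethanesulfonimide), O=S(=O)(N(c1ccccc1)S(=O)(=O)C(F)(F)F)C(F)(F)F
Why: Enolate O-sulfonylation; the only possible enolate is the tetrasubstituted C8=C9 one, so the enol triflate is regiodefined. Warming allows the slow removal of the tertiary C8 hydrogen.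

Step 9
Reactants: 14 (S)-citronellol
Product: 15 (S)-tert-butyl[(3,7-dimethyloct-6-en-1-yl)oxy]diphenylsilane
Conditions: t-BuPh2SiCl, imidazole, DMF, 0 °C → rt
Reagents that add atoms: tert-butyl(chloro)diphenylsilane, CC(C)(C)[Si](Cl)(c1ccccc1)c1ccccc1
Why: Imidazole-promoted silylation of the primary alcohol; this bulky silyl ether is chosen because it should resist the oxidative, organometallic and borane steps that follow.

Step 10
Reactants: 15 (S)-tert-butyl[(3,7-dimethyloct-6-en-1-yl)oxy]diphenylsilane
Product: 16 (S)-6-[(tert-butyldiphenylsilyl)oxy]-4-methylhexanoic acid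
Conditions: RuCl3·xH2O (2 mol %), NaIO4 (4 equiv), MeCN/EtOAc/H2O, 0 °C → rt
Reagents that add atoms: sodium periodate, [Na+].[O-]I(=O)(=O)=O; water, O
Why: RuO4-catalysed oxidative cleavage of the trisubstituted alkene; C6 of the citronellol chain becomes the carboxyl carbon and the isopropylidene end leaves as acetone. The stereocentre is remote and untouched.

Step 11
Reactants: 16 (S)-6-[(tert-butyldiphenylsilyl)oxy]-4-methylhexanoic acid
Product: 17 (R)-tert-butyl[(3-methylpent-4-en-1-yl)oxy]diphenylsilane
Conditions: Pb(OAc)4 (1.5 equiv), Cu(OAc)2·H2O (0.2 equiv), pyridine, PhH, 80 °C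
Reagents that add atoms: none
Why: Kochi oxidative decarboxylation: Pb(OAc)4 generates the primary alkyl radical with loss of CO2, and divalent copper oxidises it to the terminal alkene. The stereocentre becomes allylic but is not involved; its descriptor changes from S to R only through the priority rules.

Step 12
Reactants: 13 (4aS,8aR)-2,5,5,8a-tetramethyl-3,4,4a,5,6,7,8,8a-octahydronaphthalen-1-yl trifluoromethanesulfonate; 17 (R)-tert-butyl[(3-methylpent-4-en-1-yl)oxy]diphenylsilane
Product: 19 tert-butyl{[(3S)-3-methyl-5-[(4aS,8aR)-2,5,5,8a-tetramethyl-3,4,4a,5,6,7,8,8a-octahydronaphthalen-1-yl]pentyl]oxy}diphenylsilane, via B-alkyl-9-BBN borane 18 (not isolated)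
Conditions: 17 (1.5 equiv), 9-BBN, THF, 0 °C → rt; then 13, Pd(dppf)Cl2 (10 mol %), AsPh3 (10 mol %), Cs2CO3, DMF/H2O, rt → 50 °C
Reagents that add atoms: none
Why: B-alkyl Suzuki–Miyaura coupling: 9-BBN adds to the terminal alkene in the anti-Markovnikov sense to give 18, whose primary alkyl group is transferred to the alkenylpalladium formed by oxidative addition of zerovalent palladium to triflate 13. This forms C9–C11 and touches no stereocentre.

Step 13
Reactants: 19 tert-butyl{[(3S)-3-methyl-5-[(4aS,8aR)-2,5,5,8a-tetramethyl-3,4,4a,5,6,7,8,8a-octahydronaphthalen-1-yl]pentyl]oxy}diphenylsilane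
Product: 21 (1R,2R,4aS,8aR)-1-[(3S)-5-{[tert-butyl(diphenyl)silyl]oxy}-3-methylpentyl]-2,5,5,8a-tetramethyldecahydronaphthalen-2-ol, via tertiary alkylborane 20 (not isolated)
Conditions: BH3·THF (4 equiv), THF, 0 °C → rt; then 3 M NaOH, 30% H2O2, 0 → 40 °C
Reagents that add atoms: hydrogen peroxide, OO
Why: Hydroboration–oxidation of a tetrasubstituted alkene: boron should go to C8, away from the quaternary C10, and hydrogen to C9, both from the convex α face (the face of the C10 methyl and the C5 hydrogen, ring A blocking the other). The syn addition thus sets the C9 hydrogen and the C8 boron α together, and oxidation with retention gives the 8α-alcohol.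

Step 14
Reactants: 21 (1R,2R,4aS,8aR)-1-[(3S)-5-{[tert-butyl(diphenyl)silyl]oxy}-3-methylpentyl]-2,5,5,8a-tetramethyldecahydronaphthalen-2-ol
Product: 22 (1R,2R,4aS,8aR)-1-[(3S)-5-hydroxy-3-methylpentyl]-2,5,5,8a-tetramethyldecahydronaphthalen-2-ol
Conditions: Bu4NF, THF, rt
Reagents that add atoms: none
Why: Fluoride-mediated cleavage of the silyl ether; the tertiary alcohol and all stereocentres are untouched.

Step 15
Reactants: 22 (1R,2R,4aS,8aR)-1-[(3S)-5-hydroxy-3-methylpentyl]-2,5,5,8a-tetramethyldecahydronaphthalen-2-ol
Product: 23 (3S)-5-[(1R,2R,4aS,8aR)-2-hydroxy-2,5,5,8a-tetramethyldecahydronaphthalen-1-yl]-3-methylpentyl acetate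
Conditions: Ac2O (1.5 equiv), pyridine, CH2Cl2, 0 °C → rt
Reagents that add atoms: acetic anhydride, CC(=O)OC(C)=O
Why: Chemoselective acylation; without a nucleophilic catalyst the primary C15 hydroxyl should be acetylated while the hindered tertiary C8 hydroxyl stays free.

## Compound list

1 | 2-methylcyclohex-2-en-1-one | CC1=CCCCC1=O | starting material
2 | (E)-1-methoxy-3-(trimethylsilyloxy)buta-1,3-diene | CO/C=C/C(=C)O[Si](C)(C)C | starting material
3 | (4aS,8aS)-8-methoxy-8a-methyl-6-(trimethylsilyloxy)-3,4,4a,5,8,8a-hexahydronaphthalen-1(2H)-one (configuration at C8 not assigned) | COC1C=C(O[Si](C)(C)C)C[C@@H]2CCCC(=O)[C@]12C | intermediate (not isolated)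
4 | (4aS,8aS)-8a-methyl-3,4,4a,5-tetrahydronaphthalene-1,6(2H,8aH)-dione | O=C1CCC[C@H]2CC(=O)C=C[C@@]12C | intermediate
5 | (4a'S,8a'S)-8a'-methyl-3',4',4a',5'-tetrahydro-2'H-spiro[[1,3]dioxolane-2,1'-naphthalen]-6'(8a'H)-one | O1CCOC12[C@]3(C)C=CC(=O)C[C@@H]3CCC2 | intermediate
6 | (4a'S,8a'R)-5',8a'-dimethyl-3',4',4a',5'-tetrahydro-2'H-spiro[[1,3]dioxolane-2,1'-naphthalen]-6'(8a'H)-one (both C5' epimers) | O1CCOC12[C@]3(C)C=CC(=O)C(C)[C@@H]3CCC2 | intermediate (not isolated)
7 | (4a'S,8a'R)-5',5',8a'-trimethyl-3',4',4a',5'-tetrahydro-2'H-spiro[[1,3]dioxolane-2,1'-naphthalen]-6'(8a'H)-one | O1CCOC12[C@]3(C)C=CC(=O)C(C)(C)[C@@H]3CCC2 | intermediate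
8 | (4a'S,8a'R)-5',5',8a'-trimethyl-3',4',4a',7',8',8a'-hexahydro-2'H-spiro[[1,3]dioxolane-2,1'-naphthalen]-6'(5'H)-one | O1CCOC12[C@]3(C)CCC(=O)C(C)(C)[C@@H]3CCC2 | intermediate
9 | (4a'S,8a'R)-6'-hydrazinylidene-5',5',8a'-trimethyloctahydro-2'H-spiro[[1,3]dioxolane-2,1'-naphthalene] | O1CCOC12[C@]3(C)CCC(=NN)C(C)(C)[C@@H]3CCC2 | intermediate (not isolated)
10 | (4a'S,8a'R)-5',5',8a'-trimethyloctahydro-2'H-spiro[[1,3]dioxolane-2,1'-naphthalene] | O1CCOC12[C@]3(C)CCCC(C)(C)[C@@H]3CCC2 | intermediate
11 | (4aS,8aR)-5,5,8a-trimethyloctahydronaphthalen-1(2H)-one | O=C1[C@]2(C)CCCC(C)(C)[C@@H]2CCC1 | intermediate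
12 | (4aS,8aR)-2,5,5,8a-tetramethyloctahydronaphthalen-1(2H)-one (both C2 epimers) | O=C1[C@]2(C)CCCC(C)(C)[C@@H]2CCC1C | intermediate
13 | (4aS,8aR)-2,5,5,8a-tetramethyl-3,4,4a,5,6,7,8,8a-octahydronaphthalen-1-yl trifluoromethanesulfonate | CC1=C(OS(=O)(=O)C(F)(F)F)[C@]2(C)CCCC(C)(C)[C@@H]2CC1 | intermediate
14 | (S)-citronellol, (S)-3,7-dimethyloct-6-en-1-ol | C[C@@H](CCC=C(C)C)CCO | starting material
15 | (S)-tert-butyl[(3,7-dimethyloct-6-en-1-yl)oxy]diphenylsilane | C[C@@H](CCC=C(C)C)CCO[Si](c1ccccc1)(c1ccccc1)C(C)(C)C | intermediate
16 | (S)-6-[(tert-butyldiphenylsilyl)oxy]-4-methylhexanoic acid | C[C@@H](CCC(=O)O)CCO[Si](c1ccccc1)(c1ccccc1)C(C)(C)C | intermediate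
17 | (R)-tert-butyl[(3-methylpent-4-en-1-yl)oxy]diphenylsilane | C[C@@H](C=C)CCO[Si](c1ccccc1)(c1ccccc1)C(C)(C)C | intermediate
18 | 9-[(3S)-5-(tert-butyldiphenylsilyloxy)-3-methylpentyl]-9-borabicyclo[3.3.1]nonane | C1CCC2CCCC1B2CC[C@H](C)CCO[Si](c3ccccc3)(c3ccccc3)C(C)(C)C | intermediate (not isolated)
19 | tert-butyl{[(3S)-3-methyl-5-[(4aS,8aR)-2,5,5,8a-tetramethyl-3,4,4a,5,6,7,8,8a-octahydronaphthalen-1-yl]pentyl]oxy}diphenylsilane | CC1=C(CC[C@H](C)CCO[Si](c3ccccc3)(c3ccccc3)C(C)(C)C)[C@]2(C)CCCC(C)(C)[C@@H]2CC1 | intermediate
20 | (13S)-15-(tert-butyldiphenylsilyloxy)-10-epi-labdan-8α-ylborane (9α-H; BH2 on C8) | CC(C)(C)[Si](c3ccccc3)(c3ccccc3)OCC[C@@H](C)CC[C@@H]1[C@]2(C)CCCC(C)(C)[C@@H]2CC[C@@]1(C)B | intermediate (not isolated)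
21 | (1R,2R,4aS,8aR)-1-[(3S)-5-{[tert-butyl(diphenyl)silyl]oxy}-3-methylpentyl]-2,5,5,8a-tetramethyldecahydronaphthalen-2-ol | CC(C)(C)[Si](c3ccccc3)(c3ccccc3)OCC[C@@H](C)CC[C@@H]1[C@]2(C)CCCC(C)(C)[C@@H]2CC[C@@]1(C)O | intermediate
22 | (1R,2R,4aS,8aR)-1-[(3S)-5-hydroxy-3-methylpentyl]-2,5,5,8a-tetramethyldecahydronaphthalen-2-ol | OCC[C@@H](C)CC[C@@H]1[C@]2(C)CCCC(C)(C)[C@@H]2CC[C@@]1(C)O | intermediate
23 | (3S)-5-[(1R,2R,4aS,8aR)-2-hydroxy-2,5,5,8a-tetramethyldecahydronaphthalen-1-yl]-3-methylpentyl acetate | CC(=O)OCC[C@@H](C)CC[C@@H]1[C@]2(C)CCCC(C)(C)[C@@H]2CC[C@@]1(C)O | target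

## Step count and least certain steps

Total: 15 steps. Longest linear sequence: 12 steps (steps 1–8 and 12–15); the side chain is made in steps 9–11 and joins at step 12.

**Step 1 (key step).** Three processes may spoil it.
- Silyl transfer from 2 to the triflimide counter-ion would release an achiral silicon Lewis acid that promotes a racemic background reaction or a stepwise Mukaiyama–Michael addition, so facial selectivity would erode.
- Enone 1 lacks the vinylic α-hydrogen that usually organises the catalyst complex and may bind in two orientations.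
- 1 is a sluggish dienophile, so decomposition of the diene may outrun cycloaddition.

Fallback: give up catalytic control and resolve. From 1 and 2, an achiral aluminium Lewis acid (EtAlCl2, toluene, −40 °C → rt; then 1 M HCl) should give the racemic enedione F1. Preparative chromatography on a chiral stationary phase (amylose tris(3,5-dimethylphenylcarbamate), supercritical CO2/MeOH) would separate it, and the (4aS,8aS) enantiomer is 4, where the route is rejoined.

**Step 13.** Hydroboration of the tetrasubstituted alkene next to the quaternary C10 may be slow or incomplete. Boron may add at C9 or from the β face, and boron may migrate if heating is needed.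

Fallback: set C9 and C8 in separate operations with unambiguous regiochemistry, starting from 11 (steps 7, 8 and 12 are then not used).
- KN(SiMe3)2 and PhNTf2 would give the trisubstituted enol triflate F2.
- Coupling with borane 18 under the conditions of step 12 would give the trisubstituted alkene F3.
- Hydroboration–oxidation, with boron going to the methine carbon C8 from the convex α face, would give the secondary alcohol F4 with the C9 hydrogen α.
- Dess–Martin oxidation would give the ketone F5, and Wittig methylenation (Ph3P=CH2) the exocyclic alkene F6.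
- Epoxidation with mCPBA from the equatorial α face would give the spiro-epoxide F7.
- LiAlH4 would open it at the CH2 terminus to give 21, where the route is rejoined.

**Step 12.** Oxidative addition and transmetallation at the tetrasubstituted triflate beside C10 may be slow, so that β-hydride elimination or protodeboronation of 18 and hydrolysis of 13 back to 12 compete.

Fallback: form C9–C11 by carbonyl addition instead of cross-coupling.
- From 16, iododecarboxylation (PhI(OAc)2, I2, hν) would give the primary iodide F8.
- t-BuLi (2 equiv, Et2O, −78 °C) would give the alkyllithium F9.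
- In the presence of CeCl3, F9 should add to ketone 12 to give the tertiary carbinol F10.
- Dehydration with SOCl2/pyridine proceeds without a free cation, and hence without risk of a methyl shift from C10; it should give the more substituted ring alkene 19, where the route is rejoined.

**Step 11.** The primary radical formed on decarboxylation may be trapped as an acetate or reduced instead of being oxidised to the alkene by divalent copper, and conversion may be low.

Fallback: avoid the alkene altogether. From 16, iododecarboxylation to the iodide F8 and lithiation to the alkyllithium F9 as above, then capture with B-methoxy-9-BBN, would give the lithium borate F11. This is the transmetallating species of the B-alkyl Suzuki–Miyaura coupling and would be coupled with 13 under the palladium conditions of step 12 to give 19, where the route is rejoined.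

## Further compounds

F1 | step 1 | racemic cis-8a-methyl-3,4,4a,5-tetrahydronaphthalene-1,6(2H,8aH)-dione (4 and its mirror image) | O=C1CCC[C@H]2CC(=O)C=C[C@@]12C.O=C1CCC[C@@H]2CC(=O)C=C[C@]12C
F2 | step 13 | (4aS,8aR)-5,5,8a-trimethyl-3,4,4a,5,6,7,8,8a-octahydronaphthalen-1-yl trifluoromethanesulfonate | C1=C(OS(=O)(=O)C(F)(F)F)[C@]2(C)CCCC(C)(C)[C@@H]2CC1
F3 | step 13 | tert-butyl{[(3S)-3-methyl-5-[(4aS,8aR)-5,5,8a-trimethyl-3,4,4a,5,6,7,8,8a-octahydronaphthalen-1-yl]pentyl]oxy}diphenylsilane | C1=C(CC[C@H](C)CCO[Si](c3ccccc3)(c3ccccc3)C(C)(C)C)[C@]2(C)CCCC(C)(C)[C@@H]2CC1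
F4 | step 13 | (13S)-15-(tert-butyldiphenylsilyloxy)-17-nor-10-epi-labdan-8α-ol (9α-H) | CC(C)(C)[Si](c3ccccc3)(c3ccccc3)OCC[C@@H](C)CC[C@@H]1[C@]2(C)CCCC(C)(C)[C@@H]2CC[C@H]1O
F5 | step 13 | (13S)-15-(tert-butyldiphenylsilyloxy)-17-nor-10-epi-labdan-8-one (9α-H) | CC(C)(C)[Si](c3ccccc3)(c3ccccc3)OCC[C@@H](C)CC[C@@H]1[C@]2(C)CCCC(C)(C)[C@@H]2CCC1=O
F6 | step 13 | (13S)-15-(tert-butyldiphenylsilyloxy)-10-epi-labd-8(17)-ene (9α-H) | CC(C)(C)[Si](c3ccccc3)(c3ccccc3)OCC[C@@H](C)CC[C@@H]1[C@]2(C)CCCC(C)(C)[C@@H]2CCC1=C
F7 | step 13 | (13S)-15-(tert-butyldiphenylsilyloxy)-8α,17-epoxy-10-epi-labdane (9α-H) | CC(C)(C)[Si](c3ccccc3)(c3ccccc3)OCC[C@@H](C)CC[C@@H]1[C@]2(C)CCCC(C)(C)[C@@H]2CC[C@]14CO4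
F8 | step 12 | (R)-tert-butyl[(5-iodo-3-methylpentyl)oxy]diphenylsilane | C[C@@H](CCI)CCO[Si](c1ccccc1)(c1ccccc1)C(C)(C)C
F9 | step 12 | [(3S)-5-(tert-butyldiphenylsilyloxy)-3-methylpentyl]lithium | [Li]CC[C@H](C)CCO[Si](c1ccccc1)(c1ccccc1)C(C)(C)C
F10 | step 12 | (4aS,8aR)-1-[(3S)-5-(tert-butyldiphenylsilyloxy)-3-methylpentyl]-2,5,5,8a-tetramethyldecahydronaphthalen-1-ol (mixture at C1 and C2) | OC1(CC[C@H](C)CCO[Si](c3ccccc3)(c3ccccc3)C(C)(C)C)[C@]2(C)CCCC(C)(C)[C@@H]2CCC1C
F11 | step 11 | lithium 9-[(3S)-5-(tert-butyldiphenylsilyloxy)-3-methylpentyl]-9-methoxy-9-boranuidabicyclo[3.3.1]nonane | [Li+].CO[B-]1(CC[C@H](C)CCO[Si](c3ccccc3)(c3ccccc3)C(C)(C)C)C2CCCC1CCC2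
A1 | alternative 1 | (3S,6Z,10Z,14R)-14,15-epoxy-3,11,15-trimethyl-7-[(trimethylsilyl)methyl]hexadeca-6,10-dien-1-yl acetate | CC(=O)OCC[C@@H](C)CC/C=C(\C[Si](C)(C)C)CC/C=C(/C)CC[C@H]1OC1(C)C
A2 | alternative 1 | (3R,13S)-3-hydroxy-10-epi-labd-8(17)-en-15-yl acetate | CC(=O)OCC[C@@H](C)CC[C@@H]1[C@]2(C)CC[C@@H](O)C(C)(C)[C@@H]2CCC1=C
A3 | alternative 2 | 2-[(2E,6S)-8-(tert-butyldimethylsilyloxy)-6-methyloct-2-en-2-yl]-5,8,8-trimethylbicyclo[2.2.2]oct-5-en-2-ol (alkenyl group syn to the ring alkene) | CC(C)(C)[Si](C)(C)OCC[C@@H](C)CC/C=C(\C)[C@]1(O)C[C@@H]2C(C)=C[C@H]1CC2(C)C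
A4 | alternative 2 | potassium C7–C8 enolate of (13S)-15-(tert-butyldimethylsilyloxy)-10-epi-labd-1-en-7-one | CC(C)(C)[Si](C)(C)OCC[C@@H](C)CC[C@@H]1[C@]2(C)C=CCC(C)(C)[C@@H]2CC([O-])=C1C.[K+]
A5 | alternative 3 | methyl (2Z,8E,10Z)-10-(tert-butyldimethylsilyloxy)-3,7,7-trimethyldodeca-2,8,10-trienoate | COC(=O)/C=C(/C)CCCC(C)(C)/C=C/C(O[Si](C)(C)C(C)(C)C)=C/C
A6 | alternative 3 | methyl 7-(tert-butyldimethylsilyloxy)-10-epi-12,13,14,15,16-pentanorlabd-6-en-11-oate | COC(=O)[C@@H]1[C@]2(C)CCCC(C)(C)[C@@H]2C=C(O[Si](C)(C)C(C)(C)C)[C@@H]1C
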